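## Retrosynthetic overview

1. The target is cut at the C9–C11 bond. The strategy rests on two features: ring B carries the three-carbon array C12–C8–C9 (C8 methyl carbon, C8, quaternary C9) next to the angular quaternary C10, and the benzylic C11 sits ortho to the phenol oxygen of the arene.
2. That array is treated as an allyl unit. A C12 allylboronate adds through its γ-carbon C9 to a salicylaldehyde aryl carbonate, forming C9–C11 on the α face and leaving a C8=C12 methylene and a C11 hydroxyl.
3. The C11 hydroxyl steers hydrogen to C8 (axial β methyl). It is then removed by carbonate transfer from the phenol, ortho-quinone methide formation and hydride addition; C4 is carried as a silyl ether and finished as the exocyclic methylene.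
4. No ring is formed. Rings A and B are bought together in the (S)-Wieland–Miescher ketone (enone ring becomes ring A, saturated-ketone ring becomes ring B); the arene is bought as methyl 3-formyl-4-hydroxybenzoate and joined to C9 of ring B in the key step.

Key step: step 12

Numbering and faces: C1–C3 are the ring A CH2 groups, C4 the carbon that ends as C=CH2, C5 the ring-fusion CH, C6 and C7 the ring B CH2 groups, C8 the CH–CH3 carbon (methyl = C12), C9 the quaternary carbon with CH3 and the benzylic C11, C10 the ring-fusion C–CH3. The C10 methyl defines the β face; α is the opposite face.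

Remark on the chemistry: the C11 carbinol configuration made in step 12 and the C4 carbinol configuration made in step 6 are both erased later, so only their faces (both α) matter.

## Route

Step 1
Reactants: 1 (S)-Wieland–Miescher ketone, (S)-8a-methyl-3,4,8,8a-tetrahydronaphthalene-1,6(2H,7H)-dione
Product: 2 C3 ethylene dithioketal of 1 (spiro-1,3-dithiolane at the former enone carbonyl; C4=C5 retained; C9 ketone free)
Conditions: HS(CH2)2SH, BF3·OEt2, MeOH, 0 °C → rt
Reagents that add atoms: ethane-1,2-dithiol, SCCS
Why: Lewis-acid-catalysed dithioketalisation should take place at the conjugated C3 carbonyl in preference to the neopentyl C9 ketone, and thioketal formation leaves the double bond at C4–C5.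

Step 2
Reactants: 2 C3 ethylene dithioketal
Product: 3 (S)-8a-methyl-3,4,6,7,8,8a-hexahydronaphthalen-1(2H)-one (C9 ketone, C4=C5 alkene, C3 now CH2)
Conditions: Raney Ni (Ni–Al alloy leached with NaOH, deactivated by brief reflux in acetone), EtOH, reflux
Reagents that add atoms: none
Why: Reductive desulfurisation on nickel (Mozingo reduction) should replace both C–S bonds by C–H, and the deactivated metal is expected to spare the trisubstituted alkene and the hindered ketone.

Step 3
Reactants: 3 octalone with C9 ketone
Product: 4 methyl (8aS)-8a-methyl-1-oxo-1,2,3,4,6,7,8,8a-octahydronaphthalene-2-carboxylate (C8 methoxycarbonyl, C9 ketone; keto–enol mixture, C8 undefined)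
Conditions: NaH, (MeO)2CO, THF, reflux; then 1 M HCl
Reagents that add atoms: dimethyl carbonate, COC(=O)OC
Why: Claisen-type C-acylation of the only possible enolate (towards C8, since C10 is quaternary) should give the β-keto ester, driven by formation of its sodium enolate.

Step 4
Reactants: 4 β-keto ester
Product: 5 enol triflate, methyl (S)-8a-methyl-1-(trifluoromethanesulfonyloxy)-3,4,6,7,8,8a-hexahydronaphthalene-2-carboxylate (C8=C9, OTf on C9)
Conditions: NaH, CH2Cl2/Et2O, 0 °C; Tf2O, −78 → 0 °C
Reagents that add atoms: trifluoromethanesulfonic anhydride, O=S(=O)(OS(=O)(=O)C(F)(F)F)C(F)(F)F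
Why: O-sulfonylation of the sodium enolate of the β-keto ester should give the enol triflate with the double bond fixed at C8–C9 inside ring B.

Step 5
Reactants: 5 enol triflate
Product: 6 methyl (S)-1,8a-dimethyl-3,4,6,7,8,8a-hexahydronaphthalene-2-carboxylate (C9 methyl and C8 CO2Me on the C8=C9 double bond; C4=C5 retained)
Conditions: Me2CuLi (from CuI and MeLi), Et2O/THF, −78 → −20 °C; aq. NH4Cl
Reagents that add atoms: lithium dimethylcuprate, [Li+].C[Cu-]C
Why: Addition–elimination coupling of a Gilman cuprate with a β-triflyloxy enoate should exchange triflate for methyl, and the resulting fully substituted enoate is too hindered for a second conjugate addition.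

Step 6
Reactants: 6 dienyl ester
Product: 8 hydroxy enoate of the trans-fused series (C4–OH α; C5–H α; C8=C9 enoate intact), via C4 alkylborane 7 (not isolated)
Conditions: BH3·SMe2, THF, 0 °C → rt; then 3 M NaOH, 30% H2O2, 0 °C
Reagents that add atoms: hydrogen peroxide, OO; borane–dimethyl sulfide, [BH3-][S+](C)C (boron stays only in intermediate 7)
Why: Hydroboration–oxidation should add boron to C4 and hydrogen to C5 syn from the α face, opposite the C10 methyl, which sets the trans ring fusion at C5 and the α oxygen at C4, while the conjugated tetrasubstituted C8=C9 bond is expected to stay inert.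

Step 7
Reactants: 8 hydroxy enoate
Product: 9 C4 tert-butyldimethylsilyl ether of 8
Conditions: TBSCl, imidazole, DMF, rt
Reagents that add atoms: tert-butyldimethylsilyl chloride, CC(C)(C)[Si](C)(C)Cl
Why: Imidazole-promoted silylation of the equatorial secondary C4 alcohol should proceed normally and masks the oxygen until the final methylenation.

Step 8
Reactants: 9 silyl ether ester
Product: 10 allylic alcohol (C12–OH on the C8=C9 double bond; C4–OTBS α; C5–H α)
Conditions: i-Bu2AlH, CH2Cl2, −78 → 0 °C; aq. KNaC4H4O6 (potassium sodium tartrate)
Reagents that add atoms: none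
Why: 1,2-Reduction of the hindered enoate with i-Bu2AlH should stop at the primary allylic alcohol without touching the silyl ether or the alkene.

Step 9
Reactants: 10 allylic alcohol
Product: 11 allylic methyl carbonate of 10
Conditions: ClCO2Me, pyridine, CH2Cl2, 0 °C
Reagents that add atoms: methyl chloroformate, COC(=O)Cl
Why: Acylation of the primary alcohol with a chloroformate should give the carbonate, a leaving group that also supplies the methoxide needed in the next step.

Step 10
Reactants: 11 allylic methyl carbonate
Product: 12 pinacol allylboronate with boron on primary C12 (fragment 1; C8=C9 retained)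
Conditions: B2pin2, Pd2(dba)3 (2.5 mol %), DMSO, 50 °C
Reagents that add atoms: bis(pinacolato)diboron, CC1(C)OB(OC1(C)C)B1OC(C)(C)C(C)(C)O1
Why: Miyaura-type allylic borylation: zerovalent palladium ionises the carbonate to a π-allyl complex with loss of CO2, the released methoxide activates B2pin2, and reductive elimination should place boron on the less hindered terminus C12.

Step 11
Reactants: 13 methyl 3-formyl-4-hydroxybenzoate
Product: 14 methyl 4-(tert-butoxycarbonyloxy)-3-formylbenzoate (fragment 2)
Conditions: Boc2O, DMAP (5 mol %), i-Pr2NEt, CH2Cl2, 0 °C → rt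
Reagents that add atoms: di-tert-butyl dicarbonate, CC(C)(C)OC(=O)OC(=O)OC(C)(C)C
Why: Nucleophile-catalysed O-acylation of the acidic phenol should give the aryl tert-butyl carbonate and leave the aldehyde and the methyl ester untouched.

Step 12
Reactants: 12 C12 pinacol allylboronate (fragment 1); 14 aryl carbonate aldehyde (fragment 2)
Product: 16 homoallylic C11 carbinol (C9 quaternary with β CH3 and α CH(OH)Ar; C8=C12 exocyclic methylene; aryl carbonate and C4–OTBS intact), via C11 pinacol borate 15 (not isolated)
Conditions: PhMe (1 M), 4 Å sieves, 60 °C; then pH 7 phosphate buffer, rt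
Reagents that add atoms: none
Why: Boron of 12 binds the formyl oxygen of 14 and the allyl unit is passed on through a closed chair-like six-membered transition state (B, O, C11, C9, C8, C12), so C11 bonds to the γ-carbon C9 while the double bond moves to C8–C12 and the oxygen stays on boron as borate 15, which neutral hydrolysis converts into 16. The closest known reaction type is the thermal carbonyl allylboration with γ,γ-disubstituted pinacol allylboronates, which gives homoallylic carbinols bearing a quaternary carbon. No ring is closed; the six-membered array exists only in the transition state. C9 is set by approach of the aldehyde to the α face of the C8=C9 bond, because the pseudoaxial C10 methyl next to it screens the β face, and C11 follows from the chair with the aryl group equatorial and the C9 methyl axial, giving the diastereomer in the compound list; this centre is removed later. The step needs bonding at C9 and not at C12, α-face selectivity, and survival of the aryl carbonate: the cyclic transition state allows bonding only at the γ-carbon, the angular methyl fixes the face, and the absence of base or free alkoxide until the pH 7 quench keeps the carbonate on the phenol.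

Step 13
Reactants: 16 homoallylic C11 carbinol
Product: 17 saturated C11 carbinol with the C8 methyl β (axial; cis to the C10 methyl) and C8–H α
Conditions: [Ir(cod)(PCy3)(py)]PF6 (10 mol %), H2 (1 atm), CH2Cl2, 0 °C → rt
Reagents that add atoms: none
Why: Hydroxyl-directed homogeneous hydrogenation: the free homoallylic C11 hydroxyl on the α arm should hold the cationic iridium on the α face of the C8=C12 bond, so hydrogen reaches C8 from that face and the methyl ends β.

Step 14
Reactants: 17 saturated C11 carbinol
Product: 20 phenol with C11 as CH2 (C4–OTBS retained; all four ring stereocentres as in the target), via C11 carbonate phenoxide 18 (not isolated), via ortho-quinone methide 19 (not isolated)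
Conditions: t-BuMgCl (1.1 equiv), NaBH4 (5 equiv), THF, −78 °C → rt; aq. NH4Cl
Reagents that add atoms: none
Why: Base-triggered carbonate transfer from the aryl oxygen to the C11 alkoxide, 1,4-elimination of tert-butyl carbonate from the phenoxide and 1,4-addition of hydride to the ortho-quinone methide should leave CH2 at C11; C9 is quaternary, so the quinone methide cannot tautomerise.

Step 15
Reactants: 20 silyl ether phenol
Product: 21 C4 alcohol (C4–OH α) with free phenol
Conditions: HF·pyridine, pyridine, THF, 0 °C → rt
Reagents that add atoms: none
Why: Fluoride-mediated cleavage of the Si–O bond under buffered acidic conditions should free the C4 alcohol without touching the methyl ester.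

Step 16
Reactants: 21 C4 alcohol
Product: 22 C4 ketone (trans ring fusion, C5–H α)
Conditions: Dess–Martin periodinane, NaHCO3, CH2Cl2, 0 °C → rt
Reagents that add atoms: none
Why: Dess–Martin oxidation under bicarbonate buffer should give the ketone without enolisation towards C5, and the electron-poor phenol (para ester) is expected to resist the periodinane.

Step 17
Reactants: 22 C4 ketone
Product: 23 target, methyl 4-hydroxy-3-{[(1R,2S,4aS,8aS)-1,2,8a-trimethyl-5-methylidenedecahydronaphthalen-1-yl]methyl}benzoate
Conditions: Zn, CH2Br2, TiCl4, THF/CH2Cl2, 0 °C → rt (excess reagent for the free phenol)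
Reagents that add atoms: dibromomethane, BrCBr
Why: Takai–Lombardo methylenation with the non-basic zinc–titanium methylene reagent should convert the ketone into the exocyclic alkene without epimerising C5 and without attacking the methyl ester.

## Compound list

1 | (S)-8a-methyl-3,4,8,8a-tetrahydronaphthalene-1,6(2H,7H)-dione | O=C1CC[C@@]2(C)C(=C1)CCCC2=O | starting material
2 | C3 ethylene dithioketal of 1 (spiro-1,3-dithiolane, C4=C5, C9 ketone) | S1CCSC12CC[C@@]3(C)C(=C2)CCCC3=O | intermediate
3 | (S)-8a-methyl-3,4,6,7,8,8a-hexahydronaphthalen-1(2H)-one | C1CC[C@@]2(C)C(=C1)CCCC2=O | intermediate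
4 | methyl (8aS)-8a-methyl-1-oxo-1,2,3,4,6,7,8,8a-octahydronaphthalene-2-carboxylate (C8 undefined) | C1CC[C@@]2(C)C(=C1)CCC(C(=O)OC)C2=O | intermediate
5 | methyl (S)-8a-methyl-1-(trifluoromethanesulfonyloxy)-3,4,6,7,8,8a-hexahydronaphthalene-2-carboxylate | C1CC[C@@]2(C)C(=C1)CCC(C(=O)OC)=C2OS(=O)(=O)C(F)(F)F | intermediate
6 | methyl (S)-1,8a-dimethyl-3,4,6,7,8,8a-hexahydronaphthalene-2-carboxylate | C1CC[C@@]2(C)C(=C1)CCC(C(=O)OC)=C2C | intermediate
7 | C4 alkylborane from α-face hydroboration of 6 (drawn as the monoalkylborane) | B[C@@H]1CCC[C@@]2(C)[C@H]1CCC(C(=O)OC)=C2C | intermediate (not isolated)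
8 | 4α-hydroxy-5α-H trans-fused enoate (C8 CO2Me, C9 CH3, C8=C9) | O[C@@H]1CCC[C@@]2(C)[C@H]1CCC(C(=O)OC)=C2C | intermediate
9 | C4 tert-butyldimethylsilyl ether of 8 | CC(C)(C)[Si](C)(C)O[C@@H]1CCC[C@@]2(C)[C@H]1CCC(C(=O)OC)=C2C | intermediate
10 | allylic alcohol (C12–OH, C8=C9, C4–OTBS α, C5–H α) | CC(C)(C)[Si](C)(C)O[C@@H]1CCC[C@@]2(C)[C@H]1CCC(CO)=C2C | intermediate
11 | allylic methyl carbonate of 10 | CC(C)(C)[Si](C)(C)O[C@@H]1CCC[C@@]2(C)[C@H]1CCC(COC(=O)OC)=C2C | intermediate
12 | C12 pinacol allylboronate (fragment 1) | CC(C)(C)[Si](C)(C)O[C@@H]1CCC[C@@]2(C)[C@H]1CCC(CB3OC(C)(C)C(C)(C)O3)=C2C | intermediate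
13 | methyl 3-formyl-4-hydroxybenzoate | COC(=O)c1ccc(O)c(C=O)c1 | starting material
14 | methyl 4-(tert-butoxycarbonyloxy)-3-formylbenzoate (fragment 2) | COC(=O)c1ccc(OC(=O)OC(C)(C)C)c(C=O)c1 | intermediate
15 | C11 pinacol borate of the allylboration adduct | CC(C)(C)[Si](C)(C)O[C@@H]1CCC[C@@]2(C)[C@H]1CCC(=C)[C@@]2(C)[C@H](OB3OC(C)(C)C(C)(C)O3)c1cc(C(=O)OC)ccc1OC(=O)OC(C)(C)C | intermediate (not isolated)
16 | homoallylic C11 carbinol with quaternary C9 and C8=C12 methylene, aryl tert-butyl carbonate retained | CC(C)(C)[Si](C)(C)O[C@@H]1CCC[C@@]2(C)[C@H]1CCC(=C)[C@@]2(C)[C@H](O)c1cc(C(=O)OC)ccc1OC(=O)OC(C)(C)C | intermediate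
17 | C11 carbinol with C8 methyl β (axial) | CC(C)(C)[Si](C)(C)O[C@@H]1CCC[C@@]2(C)[C@H]1CC[C@H](C)[C@@]2(C)[C@H](O)c1cc(C(=O)OC)ccc1OC(=O)OC(C)(C)C | intermediate
18 | C11 tert-butyl carbonate with chloromagnesium phenoxide | CC(C)(C)[Si](C)(C)O[C@@H]1CCC[C@@]2(C)[C@H]1CC[C@H](C)[C@@]2(C)[C@H](OC(=O)OC(C)(C)C)c1cc(C(=O)OC)ccc1O[Mg]Cl | intermediate (not isolated)
19 | ortho-quinone methide (C11=C exocyclic to the cyclohexadienone) | CC(C)(C)[Si](C)(C)O[C@@H]1CCC[C@@]2(C)[C@H]1CC[C@H](C)[C@@]2(C)C=C1C=C(C(=O)OC)C=CC1=O | intermediate (not isolated)
20 | phenol with C11 as CH2, C4–OTBS α | CC(C)(C)[Si](C)(C)O[C@@H]1CCC[C@@]2(C)[C@H]1CC[C@H](C)[C@@]2(C)Cc1cc(C(=O)OC)ccc1O | intermediate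
21 | C4 α-alcohol with free phenol | O[C@@H]1CCC[C@@]2(C)[C@H]1CC[C@H](C)[C@@]2(C)Cc1cc(C(=O)OC)ccc1O | intermediate
22 | C4 ketone | O=C1CCC[C@@]2(C)[C@H]1CC[C@H](C)[C@@]2(C)Cc1cc(C(=O)OC)ccc1O | intermediate
23 | methyl 4-hydroxy-3-{[(1R,2S,4aS,8aS)-1,2,8a-trimethyl-5-methylidenedecahydronaphthalen-1-yl]methyl}benzoate (CNP0169318.1) | C=C1CCC[C@@]2(C)[C@H]1CC[C@H](C)[C@@]2(C)Cc1cc(C(=O)OC)ccc1O | target

## Count and risks

Total step count: 17. Longest linear sequence: 16 (steps 1–10, then 12–17); step 11 is a one-step side branch.

Steps most likely to fail: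

1. Step 12. The γ-carbon C9 is fully substituted and adjacent to quaternary C10, so bond formation may be too slow. Prolonged heating could then erode the face selectivity or move or cleave the aryl carbonate. The fallback changes the allyl metal and also bypasses steps 9 and 10. It sets out from alcohol 10, which an Appel reaction (CBr4, PPh3, CH2Cl2, 0 °C) should convert into the allylic bromide F1. Divalent chromium chloride CrCl2 in THF at rt in the presence of aldehyde 14 should then form the allylchromium dichloride F2, a trivalent chromium species, in the flask. In a Nozaki–Hiyama allylation this reagent adds through its γ-carbon C9, again through a six-membered transition state and from the α face. A pH 7 quench should give carbinol 16, where the fallback rejoins the route.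

2. Step 13. The congested C11 hydroxyl may fail to hold the iridium, or the catalyst may deactivate before turnover, which would give poor facial selectivity at C8 or no reduction. The fallback inverts the order and relies on steric control in place of direction. It sets out from 16, which is treated as in step 14 (t-BuMgCl, NaBH4, THF) and should pass through the ortho-quinone methide F3 to the methylene phenol F4. Heterogeneous hydrogenation (H2, PtO2, EtOAc, rt) is then expected to deliver hydrogen to the equatorial α side of C8, because the 1,3-related axial C10 methyl screens the β side; the axial C9 benzyl arm may oppose this, so the selectivity is uncertain. The fallback rejoins the route at 20.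

3. Step 14. Carbonate transfer to the hindered C11 alkoxide may be slow, or the electron-poor phenoxide (para ester) may be reluctant to expel the carbonate, so the ortho-quinone methide may not form cleanly. The fallback uses acid ionisation in place of base-triggered elimination. It sets out from 17 with CF3CO2H and Et3SiH in CH2Cl2 at 0 °C. The acid should first remove the tert-butyl carbonate to give the salicyl alcohol F5. F5 then loses water to the protonated form of quinone methide 19, which the silane reduces (ionic hydrogenation) to 20, where the fallback rejoins the route. Partial loss of the silyl ether would only anticipate step 15.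

## Further compounds

F1 | step 12 | allylic bromide (C12–Br on the C8=C9 double bond, C4–OTBS α) | CC(C)(C)[Si](C)(C)O[C@@H]1CCC[C@@]2(C)[C@H]1CCC(CBr)=C2C
F2 | step 12 | allylchromium dichloride formed in the flask from F1 | CC(C)(C)[Si](C)(C)O[C@@H]1CCC[C@@]2(C)[C@H]1CCC(C[Cr](Cl)Cl)=C2C
F3 | step 13 | ortho-quinone methide of the C8=C12 methylene series | CC(C)(C)[Si](C)(C)O[C@@H]1CCC[C@@]2(C)[C@H]1CCC(=C)[C@@]2(C)C=C1C=C(C(=O)OC)C=CC1=O
F4 | step 13 | methylene phenol (C8=C12, C11 as CH2, C4–OTBS α) | CC(C)(C)[Si](C)(C)O[C@@H]1CCC[C@@]2(C)[C@H]1CCC(=C)[C@@]2(C)Cc1cc(C(=O)OC)ccc1O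
F5 | step 14 | salicyl alcohol (free phenol, C11–OH, C8 methyl β, C4–OTBS α) | CC(C)(C)[Si](C)(C)O[C@@H]1CCC[C@@]2(C)[C@H]1CC[C@H](C)[C@@]2(C)[C@H](O)c1cc(C(=O)OC)ccc1O
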